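The dienone is cut between the exocyclic α-methylene carbon on ring carbon C5 of the 7-oxabicyclo[4.1.0]heptanone and the side-chain carbonyl carbon. (R)-Carvone supplies the ring and C5. Its isopropenyl group is clipped to acetyl, and the acetyl methyl becomes the =CH2 of an enol triflate. This fully oxygenated triflate, with the ring ketone parked as a silylated carbinol, is coupled with 4-methylpent-3-enal under Ni/Cr mediation. The coupling makes the bond with the 1,1-disubstituted alkene already in place and leaves the epoxide and tiglate alone. One double oxidation then unveils both ketones. A biomimetic singlet-oxygen ene reaction finally converts the prenyl terminus into the (E)-γ-hydroperoxy enone.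

Key step: step 9

Convention: carvone numbering is kept for the ring in all names (C1 = carbonyl carbon or its carbinol, C2 = methyl-bearing carbon, C3, C4, C5 = carbon bearing the side chain, C6 = oxygenated carbon between C5 and C1); β is the ring face that carries the C5 side chain and α is the opposite face.
Assumption: the side-chain carbinol carbon of 15 and 16 is expected as a mixture of both epimers and is written without configuration, because step 11 turns it into a carbonyl carbon.

Step 1
Reactants: 1 (R)-(−)-carvone
Product: 3 (5S,6S)-6-hydroxycarvone (6α-OH trans to the 5β-isopropenyl group), via lithium dienolate 2 (not isolated)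
Conditions: LDA, THF, −78 °C; then Davis oxaziridine, −78 °C; AcOH quench
Reagents that add atoms: 3-phenyl-2-(phenylsulfonyl)-1,2-oxaziridine (Davis oxaziridine), O=S(=O)(c1ccccc1)N1OC1c1ccccc1
Why: Kinetic α'-deprotonation at C6 gives the cross-conjugated dienolate, and the Davis enolate hydroxylation should deliver oxygen to the α face, anti to the neighbouring 5β-isopropenyl group, which sets C6 as the 5,6-trans (diequatorial and also thermodynamically preferred) ketol.

Step 2
Reactants: 3 (5S,6S)-6-hydroxycarvone; 4 tigloyl chloride
Product: 5 6α-tigloyloxycarvone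
Conditions: Et3N, DMAP (cat.), CH2Cl2, 0 °C to rt
Reagents that add atoms: none
Why: DMAP-catalysed acyl transfer from an acid chloride to a secondary alcohol (Steglich-type nucleophilic catalysis) forms the ester without touching C5 or C6, and the E-configured tiglate is the stable alkene isomer, so no geometric drift is expected.

Step 3
Reactants: 5 6α-tigloyloxycarvone
Product: 6 6α-tigloyloxy-cis-carveol (1β-OH, cis to the isopropenyl group and trans to the tiglate)
Conditions: NaBH4, CeCl3·7H2O, MeOH, −78 to −40 °C
Reagents that add atoms: none
Why: Luche reduction gives clean 1,2-reduction of the enone, and axial hydride delivery from the α face, as in the reduction of carvone to cis-carveol, should place the new C1 hydroxyl equatorial on the β face, while the hindered conjugated tiglate neither reduces nor migrates at low temperature.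

Step 4
Reactants: 6 6α-tigloyloxy-cis-carveol
Product: 7 2,3β-epoxy alcohol (epoxide oxygen, 1-OH and isopropenyl group on the β face, tiglate on the α face)
Conditions: VO(acac)2 (cat.), t-BuOOH (decane), CH2Cl2, 0 °C to rt
Reagents that add atoms: tert-butyl hydroperoxide, CC(C)(C)OO
Why: Vanadium-catalysed hydroxyl-directed epoxidation of an allylic alcohol delivers oxygen from the face of the bound 1β-alkoxide, which sets C2 and C3 as the β-epoxide (cis to the C5 group, the face that nucleophilic epoxidation of the enone would not reach) and leaves the undirected isopropenyl and the electron-poor tiglate alkenes alone.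

Step 5
Reactants: 7 2,3β-epoxy alcohol
Product: 8 1β-O-triethylsilyl ether of 7
Conditions: TESOTf, 2,6-lutidine, CH2Cl2, −78 to 0 °C
Reagents that add atoms: triethylsilyl trifluoromethanesulfonate, CC[Si](CC)(CC)OS(=O)(=O)C(F)(F)F
Why: Silylation of the hindered secondary carbinol with a silyl triflate and a non-nucleophilic base masks C1–OH against alkoxide formation, acyl migration and O-sulfonylation in step 7 without affecting any stereocentre.

Step 6
Reactants: 8 1β-O-triethylsilyl ether
Product: 10 5β-acetyl compound (methyl ketone), via secondary ozonide 9 (not isolated)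
Conditions: O3, CH2Cl2, −78 °C (Sudan Red 7B end point); then Me2S, −78 °C to rt
Reagents that add atoms: ozone, [O-][O+]=O
Why: Ozonolysis (Criegee mechanism) with reductive work-up cleaves the electron-rich 1,1-disubstituted alkene far faster than the conjugated tiglate, so that titration to the dye end point should remove only the =CH2 carbon and leave C5 untouched.

Step 7
Reactants: 10 5β-acetyl compound
Product: 12 enol triflate (5β-[1-(trifluoromethylsulfonyloxy)ethenyl] compound), via potassium enolate 11 (not isolated)
Conditions: KHMDS, THF, −78 °C (ketone added to base); then Comins reagent, −78 °C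
Reagents that add atoms: N-(5-chloropyridin-2-yl)bis(trifluoromethanesulfonimide) (Comins reagent), O=S(=O)(N(c1ccc(Cl)cn1)S(=O)(=O)C(F)(F)F)C(F)(F)F
Why: Kinetic deprotonation of the methyl ketone on its unhindered CH3 side followed by O-sulfonylation (enol triflate synthesis) turns the former carvone methyl group into the =CH2 of a 2-triflyloxy-1-alkene, and the low temperature and inverse addition suppress enolate equilibration to C5 and hence epimerisation or β-elimination of the tiglate.

Step 8
Reactants: 13 4-methylpent-3-en-1-ol
Product: 14 4-methylpent-3-enal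
Conditions: Dess–Martin periodinane, CH2Cl2, 0 °C to rt
Reagents that add atoms: none
Why: Dess–Martin oxidation of the primary homoallylic alcohol stops at the aldehyde under nearly neutral conditions, which should keep the β,γ-alkene out of conjugation.

Step 9
Reactants: 12 enol triflate; 14 4-methylpent-3-enal
Product: 15 coupling product (5β-(3-hydroxy-6-methylhepta-1,5-dien-2-yl) compound, both carbinol epimers)
Conditions: CrCl2 (excess), NiCl2 (cat.), degassed DMF, rt
Reagents that add atoms: none
Why: Ni(0), formed in situ from NiCl2 and CrCl2, inserts into the C–OTf bond of 12, the alkenylnickel species transmetalates to Cr(III), and the resulting alkenylchromium(III) reagent adds 1,2 to the aldehyde carbon of 14, which makes the bond between the methylene-bearing sp2 carbon on ring C5 and the future side-chain carbonyl carbon with the C=CH2 unit already in place. The closest known reaction type is the Nozaki–Hiyama–Kishi coupling of 2-triflyloxy-1-alkenes with aldehydes. No ring is closed. The only new stereocentre, the side-chain carbinol carbon, is not controlled by the substrate and needs no control because step 11 erases it, while C1, C5, C6 and the epoxide carbons are not touched under these neutral conditions. The step needs chemoselectivity for the aldehyde over the tiglate, the epoxide and the silyl ether, which the low basicity and strong aldehyde preference of organochromium(III) reagents secure, and the same mildness keeps the isomerisation-prone β,γ-unsaturated aldehyde out of conjugation. Holding ring C1 at the carbinol level is what makes the step viable, because an α,β-epoxy-α'-acyloxy ketone would be reduced by Cr(II).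

Step 10
Reactants: 15 coupling product
Product: 16 diol (free 1β-OH and side-chain carbinol)
Conditions: HF·pyridine, pyridine, THF, 0 °C
Reagents that add atoms: none
Why: Fluoride-induced cleavage of the Si–O bond with pyridine-buffered HF frees the C1 carbinol under conditions that are too weakly acidic to open the epoxide and too weakly basic to move the tiglate.

Step 11
Reactants: 16 diol
Product: 17 diketone (5β-(6-methyl-3-oxohepta-1,5-dien-2-yl) epoxy ketone tiglate)
Conditions: Dess–Martin periodinane (excess), CH2Cl2, 0 °C to rt
Reagents that add atoms: none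
Why: Twofold Dess–Martin oxidation converts the ring carbinol and the side-chain carbinol into the two ketones in one operation, which erases both temporary stereocentres, and the near-neutral medium should spare the epoxide, the C6 centre and the skipped enone.

Step 12
Reactants: 17 diketone
Product: 18 target CNP0284595.1
Conditions: O2, tetraphenylporphyrin (cat.), visible light, CH2Cl2, −20 °C
Reagents that add atoms: dioxygen, O=O
Why: Schenck ene reaction, in which singlet oxygen attacks only the electron-rich trisubstituted alkene (the α-methylene ketone and the tiglate are electron-poor), bonds to the dimethyl-substituted carbon and takes a hydrogen from the doubly activated CH2 next to the ketone, so that the alkene moves into conjugation with E geometry and the tertiary hydroperoxide forms as in the presumed biosynthesis, with no new stereocentre.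

Compound list
1 | (R)-(−)-carvone, (5R)-2-methyl-5-(prop-1-en-2-yl)cyclohex-2-en-1-one | C=C(C)[C@@H]1CC=C(C)C(=O)C1 | starting material
2 | lithium cross-conjugated dienolate of 1 (C1–O−, C1=C6) | C=C(C)[C@@H]1CC=C(C)C([O-])=C1.[Li+] | intermediate (not isolated)
3 | (5S,6S)-6-hydroxycarvone, 6α-OH trans to the 5β-isopropenyl group | C=C(C)[C@@H]1CC=C(C)C(=O)[C@H]1O | intermediate
4 | tigloyl chloride, (E)-2-methylbut-2-enoyl chloride | C/C=C(\C)C(=O)Cl | starting material
5 | 6α-tigloyloxycarvone | C=C(C)[C@@H]1CC=C(C)C(=O)[C@H]1OC(=O)/C(C)=C/C | intermediate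
6 | 6α-tigloyloxy-cis-carveol, 1β-OH | C=C(C)[C@@H]1CC=C(C)[C@H](O)[C@H]1OC(=O)/C(C)=C/C | intermediate
7 | 2,3β-epoxy-1β-hydroxy-6α-tigloyloxy compound with 5β-isopropenyl group | C=C(C)[C@@H]1C[C@@H]2O[C@]2(C)[C@H](O)[C@H]1OC(=O)/C(C)=C/C | intermediate
8 | 1β-O-triethylsilyl ether of 7 | C=C(C)[C@@H]1C[C@@H]2O[C@]2(C)[C@H](O[Si](CC)(CC)CC)[C@H]1OC(=O)/C(C)=C/C | intermediate
9 | secondary ozonide (3-methyl-1,2,4-trioxolan-3-yl group on C5) of 8 | CC1(OCOO1)[C@@H]1C[C@@H]2O[C@]2(C)[C@H](O[Si](CC)(CC)CC)[C@H]1OC(=O)/C(C)=C/C | intermediate (not isolated)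
10 | 5β-acetyl-2,3β-epoxy-1β-triethylsilyloxy-6α-tigloyloxy compound | CC(=O)[C@@H]1C[C@@H]2O[C@]2(C)[C@H](O[Si](CC)(CC)CC)[C@H]1OC(=O)/C(C)=C/C | intermediate
11 | terminal potassium enolate of 10 | C=C([O-])[C@@H]1C[C@@H]2O[C@]2(C)[C@H](O[Si](CC)(CC)CC)[C@H]1OC(=O)/C(C)=C/C.[K+] | intermediate (not isolated)
12 | enol triflate, 5β-[1-(trifluoromethylsulfonyloxy)ethenyl] compound | C=C(OS(=O)(=O)C(F)(F)F)[C@@H]1C[C@@H]2O[C@]2(C)[C@H](O[Si](CC)(CC)CC)[C@H]1OC(=O)/C(C)=C/C | intermediate
13 | 4-methylpent-3-en-1-ol | CC(C)=CCCO | starting material
14 | 4-methylpent-3-enal | CC(C)=CCC=O | intermediate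
15 | coupling product, 5β-(3-hydroxy-6-methylhepta-1,5-dien-2-yl) compound, both carbinol epimers | C=C(C(O)CC=C(C)C)[C@@H]1C[C@@H]2O[C@]2(C)[C@H](O[Si](CC)(CC)CC)[C@H]1OC(=O)/C(C)=C/C | intermediate
16 | diol, 1β-OH and side-chain carbinol free, both carbinol epimers | C=C(C(O)CC=C(C)C)[C@@H]1C[C@@H]2O[C@]2(C)[C@H](O)[C@H]1OC(=O)/C(C)=C/C | intermediate
17 | diketone, 5β-(6-methyl-3-oxohepta-1,5-dien-2-yl)-2,3β-epoxy-6α-tigloyloxy ketone | C=C(C(=O)CC=C(C)C)[C@@H]1C[C@@H]2O[C@]2(C)C(=O)[C@H]1OC(=O)/C(C)=C/C | intermediate
18 | (1S,3S,4S,6S)-4-[(4E)-6-hydroperoxy-6-methyl-3-oxohepta-1,4-dien-2-yl]-1-methyl-2-oxo-7-oxabicyclo[4.1.0]heptan-3-yl (2E)-2-methylbut-2-enoate | C=C(C(=O)/C=C/C(C)(C)OO)[C@@H]1C[C@@H]2O[C@]2(C)C(=O)[C@H]1OC(=O)/C(C)=C/C | target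

Total step count: 12.
Longest linear sequence: 11 steps (steps 1–7 and 9–12).

Steps most likely to fail

1. **Step 12.** Hydrogen abstraction may show poor regioselectivity, taking a methyl C–H instead of the CH2 next to the ketone. Prolonged irradiation may also slowly over-oxidise the tiglate.
   - Fallback: it sets out from 12 and comes back at 18, and it brings the peroxide in ready-made.
   - Commercial methyl 4-methylpent-3-enoate F1 is photooxygenated at the outset, where regioisomers are cheap to separate, to methyl (E)-4-hydroperoxy-4-methylpent-2-enoate F2.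
   - 2-Methoxypropene with PPTS gives the peroxyketal ester F3. LiOH gives the peroxyketal acid F4. The Ghosez reagent (1-chloro-N,N,2-trimethylprop-1-en-1-amine) gives the peroxyketal acid chloride F5.
   - In parallel, 12 is desilylated with buffered HF·pyridine to the hydroxy triflate F6. F6 is oxidised with Dess–Martin periodinane to the keto triflate F7. F7 is stannylated (Me3SnSnMe3, Pd(PPh3)4, LiCl, THF) to the keto alkenylstannane F8.
   - A phosphine-free Stille acylation of F8 with F5 (Pd2(dba)3, AsPh3, THF) forms the same carbon–carbon bond and gives the peroxyketal of the target F9. Aqueous acetic acid then releases 18.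

2. **Step 9.** Oxidative addition or transmetalation may be sluggish at the hindered triflate. The alkenylmetal species may be protodemetalated, and the aldehyde may drift into conjugation before it is consumed.
   - Fallback: it sets out from 12 and comes back at 17, and it forms the bond at the ketone level with reversed roles of metal and electrophile.
   - 12 is stannylated (Me3SnSnMe3, Pd(PPh3)4, LiCl) to the silyl-protected alkenylstannane F10.
   - Commercial 4-methylpent-3-enoic acid F11 is converted with the Ghosez reagent into 4-methylpent-3-enoyl chloride F12.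
   - Stille acylation of F10 with F12 under 1 atm CO, which suppresses decarbonylation, gives the silyl-protected enone F13.
   - Buffered HF·pyridine gives the hydroxy enone F14, and a single Dess–Martin oxidation returns to 17.

3. **Step 7.** Proton transfer between ketone and enolate may move the enolate to C5, followed by loss of the tiglate through β-elimination. Excess base may also eliminate the triflate.
   - Fallback: it sets out from 10 and comes back at 15, and it avoids enolate chemistry altogether.
   - 10 is condensed with hydrazine hydrate (Et3N, EtOH, rt) to the hydrazone F15.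
   - Barton iodination (I2, tetramethylguanidine, THF, 0 °C) gives the 2-iodoalkene F16.
   - F16 takes the place of 12 in the Ni/Cr coupling with 14 and gives 15.

Further compounds
F1 | step 12 | methyl 4-methylpent-3-enoate (commercial) | COC(=O)CC=C(C)C
F2 | step 12 | methyl (E)-4-hydroperoxy-4-methylpent-2-enoate | COC(=O)/C=C/C(C)(C)OO
F3 | step 12 | methyl (E)-4-[(2-methoxypropan-2-yl)peroxy]-4-methylpent-2-enoate | COC(=O)/C=C/C(C)(C)OOC(C)(C)OC
F4 | step 12 | (E)-4-[(2-methoxypropan-2-yl)peroxy]-4-methylpent-2-enoic acid | OC(=O)/C=C/C(C)(C)OOC(C)(C)OC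
F5 | step 12 | (E)-4-[(2-methoxypropan-2-yl)peroxy]-4-methylpent-2-enoyl chloride | O=C(Cl)/C=C/C(C)(C)OOC(C)(C)OC
F6 | step 12 | hydroxy triflate (12 without the silyl group) | C=C(OS(=O)(=O)C(F)(F)F)[C@@H]1C[C@@H]2O[C@]2(C)[C@H](O)[C@H]1OC(=O)/C(C)=C/C
F7 | step 12 | keto triflate | C=C(OS(=O)(=O)C(F)(F)F)[C@@H]1C[C@@H]2O[C@]2(C)C(=O)[C@H]1OC(=O)/C(C)=C/C
F8 | step 12 | keto alkenylstannane, 5β-[1-(trimethylstannyl)ethenyl] epoxy ketone tiglate | C=C([Sn](C)(C)C)[C@@H]1C[C@@H]2O[C@]2(C)C(=O)[C@H]1OC(=O)/C(C)=C/C
F9 | step 12 | 2-methoxypropan-2-yl peroxyketal of the target | C=C(C(=O)/C=C/C(C)(C)OOC(C)(C)OC)[C@@H]1C[C@@H]2O[C@]2(C)C(=O)[C@H]1OC(=O)/C(C)=C/C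
F10 | step 9 | silyl-protected alkenylstannane | C=C([Sn](C)(C)C)[C@@H]1C[C@@H]2O[C@]2(C)[C@H](O[Si](CC)(CC)CC)[C@H]1OC(=O)/C(C)=C/C
F11 | step 9 | 4-methylpent-3-enoic acid (commercial) | CC(C)=CCC(=O)O
F12 | step 9 | 4-methylpent-3-enoyl chloride | CC(C)=CCC(=O)Cl
F13 | step 9 | silyl-protected enone | C=C(C(=O)CC=C(C)C)[C@@H]1C[C@@H]2O[C@]2(C)[C@H](O[Si](CC)(CC)CC)[C@H]1OC(=O)/C(C)=C/C
F14 | step 9 | hydroxy enone | C=C(C(=O)CC=C(C)C)[C@@H]1C[C@@H]2O[C@]2(C)[C@H](O)[C@H]1OC(=O)/C(C)=C/C
F15 | step 7 | hydrazone of 10 | CC(=NN)[C@@H]1C[C@@H]2O[C@]2(C)[C@H](O[Si](CC)(CC)CC)[C@H]1OC(=O)/C(C)=C/C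
F16 | step 7 | 2-iodoalkene, 5β-(1-iodoethenyl) compound | C=C(I)[C@@H]1C[C@@H]2O[C@]2(C)[C@H](O[Si](CC)(CC)CC)[C@H]1OC(=O)/C(C)=C/C
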